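**Retrosynthetic overview**

1. The (2R)-hemiketal is released last by hydrogenolysis of the (2R)-mixed ketal 23, which carries a (1S)-1-phenylethoxy group at C2. The same operation removes two benzyl ethers and saturates a C5 alkyne to the 3-methylbutyl chain.
2. Ketal 23 comes from racemic hemiketal 21 by acid-catalysed ketal exchange with (S)-1-phenylethanol and chromatographic separation at C2. Hemiketal 21 comes from dioxolane ketone 19 by hydrolysis.
3. Key disconnection: 19 is cut into the aryne from silyl triflate 7 and carboxylic acid 16. Insertion of the aryne into the C(acyl)–O bond of the acid forms the O1–C8a and C4–C4a bonds together.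
4. Enabling feature: in the chroman-4-one, the ring oxygen O1 (on C8a) and the ketone carbon C4 (on C4a) sit on adjacent carbons of the benzene ring, so the bicycle is a cyclized ortho-hydroxyaryl ketone. The C5 chain is carried as an alkyne, a higher oxidation level that should polarize the aryne.
5. Ring order: the benzene ring (from 4-(benzyloxy)phenol, 3 steps to 7) and the pyranone ring (from 4-hydroxy-6-methyl-2-pyranone, 5 steps to 16) are bought. The dihydropyranone ring of the chromanone closes last (O1–C2, step 10).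

Key step: step 9

Assumption: a free 2-hydroxychroman-4-one can epimerize at C2 by ring opening to the 1,3-diketone, so C2 is fixed as a mixed ketal and released only in the last step under neutral conditions; the target is written as its 4-hydroxy-2-pyranone tautomer and should be handled cold and free of acid and base.

**Route**

Step 1
Reactants: 1 4-(benzyloxy)phenol
Product: 2 4-(benzyloxy)-2,6-dibromophenol
Conditions: NBS (2.1 equiv), iPr2NH (10 mol%), CH2Cl2, 0 °C → rt
Reagents that add atoms: N-bromosuccinimide, O=C1CCC(=O)N1Br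
Why: Electrophilic aromatic bromination in which the free phenol (amine-assisted ortho delivery) should direct both bromines to its two ortho positions, the para position being blocked by the benzyloxy group.

Step 2
Reactants: 2 4-(benzyloxy)-2,6-dibromophenol
Product: 5 4-(benzyloxy)-2-bromo-6-(trimethylsilyl)phenyl trifluoromethanesulfonate, via aryl trimethylsilyl ether 3 (not isolated), via lithium 2-bromo-6-silylphenoxide 4 (not isolated)
Conditions: (Me3Si)2NH, THF, 65 °C; evaporate; n-BuLi (1.05 equiv), THF, −78 °C; Tf2O, −78 °C → rt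
Reagents that add atoms: hexamethyldisilazane, C[Si](C)(C)N[Si](C)(C)C; triflic anhydride, O=S(=O)(OS(=O)(=O)C(F)(F)F)C(F)(F)F
Why: O-silylation, bromine–lithium exchange at one of the two equivalent bromides and retro-Brook 1,3-silyl shift from O to C should give phenoxide 4, whose O-triflation completes a fluoride-triggered ortho-silylaryl triflate aryne precursor while the second bromide is kept.

Step 3
Reactants: 5 4-(benzyloxy)-2-bromo-6-(trimethylsilyl)phenyl trifluoromethanesulfonate; 6 3-methylbut-1-yne
Product: 7 4-(benzyloxy)-2-(3-methylbut-1-yn-1-yl)-6-(trimethylsilyl)phenyl trifluoromethanesulfonate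
Conditions: Pd(PhCN)2Cl2 (3 mol%), [HP(t-Bu)3]BF4 (6 mol%), CuI (2 mol%), iPr2NH, dioxane, 25 °C, sealed vessel
Reagents that add atoms: none
Why: Sonogashira coupling in which, with a bulky trialkylphosphine, the C–Br bond should undergo oxidative addition in preference to the triflate that is shielded by two ortho substituents, while the fluoride-free amine conditions leave the C–Si bond intact.

Step 4
Reactants: 8 4-hydroxy-6-methyl-2H-pyran-2-one
Product: 9 4-(benzyloxy)-6-methyl-2H-pyran-2-one
Conditions: BnOH, PPh3, DIAD, THF, 0 °C → rt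
Reagents that add atoms: benzyl alcohol, OCc1ccccc1
Why: Mitsunobu alkylation, which is known to alkylate 4-hydroxy-2-pyranones on the 4-oxygen and avoids the C3-benzylation that benzyl halide and base can give.

Step 5
Reactants: 9 4-(benzyloxy)-6-methyl-2H-pyran-2-one
Product: 11 [4-(benzyloxy)-2-oxo-2H-pyran-6-yl]acetic acid, via lithium dienolate 10 (not isolated)
Conditions: LiN(iPr)2, THF, −78 °C; CO2, −78 °C; cold 1 M HCl work-up
Reagents that add atoms: carbon dioxide, O=C=O
Why: Vinylogous deprotonation of the C6 methyl group of a 4-alkoxy-6-methyl-2-pyranone followed by carboxylation of the dienolate at its terminal carbon should give the acetic acid, which is used promptly and kept cold to avoid decarboxylation.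

Step 6
Reactants: 11 [4-(benzyloxy)-2-oxo-2H-pyran-6-yl]acetic acid; 12 Meldrum's acid (2,2-dimethyl-1,3-dioxane-4,6-dione)
Product: 14 allyl 4-[4-(benzyloxy)-2-oxo-2H-pyran-6-yl]-3-oxobutanoate, via acyl Meldrum's acid 13 (not isolated)
Conditions: DCC, DMAP, CH2Cl2, 0 → 25 °C; filter; allyl alcohol, toluene, 90 °C
Reagents that add atoms: allyl alcohol, C=CCO
Why: C-acylation of Meldrum's acid and thermal alcoholysis through the acylketene (loss of acetone and CO2) is the standard two-carbon homologation of a carboxylic acid to a β-keto ester and avoids strong base on the acidic pyranonyl methylene.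

Step 7
Reactants: 14 allyl 4-[4-(benzyloxy)-2-oxo-2H-pyran-6-yl]-3-oxobutanoate
Product: 15 allyl 2-(2-{[4-(benzyloxy)-2-oxo-2H-pyran-6-yl]methyl}-1,3-dioxolan-2-yl)acetate
Conditions: Me3SiOCH2CH2OSiMe3, TMSOTf (5 mol%), CH2Cl2, −78 → −20 °C; pyridine quench
Reagents that add atoms: 1,2-bis(trimethylsilyloxy)ethane, C[Si](C)(C)OCCO[Si](C)(C)C
Why: Silyl triflate-catalysed ketalization with the bis-silyl ether of ethylene glycol should convert the ketone flanked by two acidic methylene groups into the dioxolane at low temperature without transesterification, and the cyclic ketal removes the C–H acidity and cannot be lost irreversibly by β-elimination in the key step.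

Step 8
Reactants: 15 allyl 2-(2-{[4-(benzyloxy)-2-oxo-2H-pyran-6-yl]methyl}-1,3-dioxolan-2-yl)acetate
Product: 16 2-(2-{[4-(benzyloxy)-2-oxo-2H-pyran-6-yl]methyl}-1,3-dioxolan-2-yl)acetic acid
Conditions: Pd(PPh3)4 (3 mol%), morpholine, THF, 25 °C; work-up at pH 4
Reagents that add atoms: none
Why: Tsuji–Trost deallylation (π-allylpalladium formation and capture by morpholine) frees the acid under neutral conditions that spare the dioxolane, the benzyl ether and the base-sensitive pyranone.

Step 9
Reactants: 16 2-(2-{[4-(benzyloxy)-2-oxo-2H-pyran-6-yl]methyl}-1,3-dioxolan-2-yl)acetic acid; 7 4-(benzyloxy)-2-(3-methylbut-1-yn-1-yl)-6-(trimethylsilyl)phenyl trifluoromethanesulfonate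
Product: 19 1-[4-(benzyloxy)-2-hydroxy-6-(3-methylbut-1-yn-1-yl)phenyl]-2-(2-{[4-(benzyloxy)-2-oxo-2H-pyran-6-yl]methyl}-1,3-dioxolan-2-yl)ethan-1-one, via 3-alkynylbenzyne 17 (not isolated), via cesium 2-(acyloxy)aryl anion 18 (not isolated)
Conditions: 16 (1.3 equiv), 7 (1.0 equiv), CsF (4 equiv), THF, 125 °C, sealed tube
Reagents that add atoms: none
Why: Fluoride-induced 1,2-elimination of 7 gives aryne 17; the cesium carboxylate of 16 should add through oxygen to the aryne carbon remote from the alkyne (the future C8a), and the ortho-acyloxy aryl anion 18 then attacks its own ester carbonyl (4-exo-trig) to a benzoxetane alkoxide that opens to the ortho-acyl phenoxide, so that the aryne is formally inserted into the C(acyl)–O bond and the O1–C8a and C4–C4a bonds are formed together. The closest known reaction type is the insertion of fluoride-generated arynes into the C–O bond of carboxylic acids to give ortho-hydroxyaryl ketones under these conditions, an in situ anionic Fries-type 1,3-shift of the acyl group from O to C. No ring of the target is closed here (the four-membered ring is transient) and no stereocenter is formed. The step needs regioselective attack at one of the two aryne carbons: the sp-carbon substituent next to the aryne is inductively withdrawing and slender, which should distort the aryne so that the nucleophile enters at the distal carbon and the aryl anion develops beside the alkyne, as is known for 3-alkoxy- and 3-haloarynes and as a saturated 3-methylbutyl group would not secure. It also needs chemoselectivity: the carboxylate is the only anionic nucleophile, the dioxolane removes the acidic methylene protons and the decarboxylation of a free β-keto acid, and the 4-benzyloxy-2-pyranone should be only a sluggish diene toward the aryne, which is kept the limiting reagent.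

Step 10
Reactants: 19 1-[4-(benzyloxy)-2-hydroxy-6-(3-methylbut-1-yn-1-yl)phenyl]-2-(2-{[4-(benzyloxy)-2-oxo-2H-pyran-6-yl]methyl}-1,3-dioxolan-2-yl)ethan-1-one
Product: 21 racemic 7-(benzyloxy)-2-{[4-(benzyloxy)-2-oxo-2H-pyran-6-yl]methyl}-2-hydroxy-5-(3-methylbut-1-yn-1-yl)-2,3-dihydro-4H-chromen-4-one, via open-chain 1,3-diketone 20 (not isolated)
Conditions: 1 M aq. HCl, THF, 25 °C
Reagents that add atoms: water, O
Why: Acid-catalysed hydrolysis of the dioxolane (assisted by the neighbouring phenol) should give diketone 20, which closes the chromanone ring by 6-exo-trig addition of the phenol to the C2 ketone, the aqueous medium and ambient temperature disfavouring dehydration to the chromone; C2 is racemic at this stage.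

Step 11
Reactants: 21 racemic 7-(benzyloxy)-2-{[4-(benzyloxy)-2-oxo-2H-pyran-6-yl]methyl}-2-hydroxy-5-(3-methylbut-1-yn-1-yl)-2,3-dihydro-4H-chromen-4-one; 22 (S)-1-phenylethanol
Product: 23 (2R)-7-(benzyloxy)-2-{[4-(benzyloxy)-2-oxo-2H-pyran-6-yl]methyl}-5-(3-methylbut-1-yn-1-yl)-2-[(1S)-1-phenylethoxy]-2,3-dihydro-4H-chromen-4-one
Conditions: 22 (20 equiv, recovered), PPTS (10 mol%), 4 Å MS, CH2Cl2, 0 → 25 °C; chromatography on Et3N-buffered silica
Reagents that add atoms: none
Why: Acid-catalysed ketal exchange through the cyclic oxocarbenium ion at C2, the reaction type by which 2-hydroxychromanones form 2-alkoxy ketals in alcohols, should give material of both C2 configurations as separable diastereomers because of the auxiliary; the (2R,1′S) ketal 23 is isolated by chromatography with its configuration to be secured by X-ray or NOE analysis, and the fraction of opposite C2 configuration is re-equilibrated under the same reversible conditions.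

Step 12
Reactants: 23 (2R)-7-(benzyloxy)-2-{[4-(benzyloxy)-2-oxo-2H-pyran-6-yl]methyl}-5-(3-methylbut-1-yn-1-yl)-2-[(1S)-1-phenylethoxy]-2,3-dihydro-4H-chromen-4-one
Product: 24 (2R)-2,7-dihydroxy-2-[(4-hydroxy-2-oxo-2H-pyran-6-yl)methyl]-5-(3-methylbutyl)-2,3-dihydro-4H-chromen-4-one
Conditions: H2 (1 atm), 10% Pd/C, EtOAc, 0 → 20 °C; filtration and evaporation below 20 °C
Reagents that add atoms: none
Why: Heterogeneous hydrogenation should saturate the alkyne to the 3-methylbutyl chain and cleave the three benzylic C–O bonds (two benzyl ethers and the 1-phenylethyl ketal ether), and because only the O–CH(CH3)Ph bond is broken while both C2–O bonds stay intact, the (2R) configuration passes unchanged into the hemiketal under neutral conditions.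

**Compound list**

1 | 4-(benzyloxy)phenol | Oc1ccc(OCc2ccccc2)cc1 | starting material
2 | 4-(benzyloxy)-2,6-dibromophenol | Oc1c(Br)cc(OCc2ccccc2)cc1Br | intermediate
3 | [4-(benzyloxy)-2,6-dibromophenoxy]trimethylsilane (not isolated) | C[Si](C)(C)Oc1c(Br)cc(OCc2ccccc2)cc1Br | intermediate
4 | lithium 4-(benzyloxy)-2-bromo-6-(trimethylsilyl)phenoxide (not isolated) | [Li+].[O-]c1c(Br)cc(OCc2ccccc2)cc1[Si](C)(C)C | intermediate
5 | 4-(benzyloxy)-2-bromo-6-(trimethylsilyl)phenyl trifluoromethanesulfonate | FC(F)(F)S(=O)(=O)Oc1c(Br)cc(OCc2ccccc2)cc1[Si](C)(C)C | intermediate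
6 | 3-methylbut-1-yne | CC(C)C#C | starting material
7 | 4-(benzyloxy)-2-(3-methylbut-1-yn-1-yl)-6-(trimethylsilyl)phenyl trifluoromethanesulfonate | FC(F)(F)S(=O)(=O)Oc1c(C#CC(C)C)cc(OCc2ccccc2)cc1[Si](C)(C)C | intermediate
8 | 4-hydroxy-6-methyl-2H-pyran-2-one | Cc1cc(O)cc(=O)o1 | starting material
9 | 4-(benzyloxy)-6-methyl-2H-pyran-2-one | Cc1cc(OCc2ccccc2)cc(=O)o1 | intermediate
10 | lithium [4-(benzyloxy)-2-oxo-2H-pyran-6-yl]methanide, the dienolate (not isolated) | [Li+].[CH2-]c1cc(OCc2ccccc2)cc(=O)o1 | intermediate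
11 | [4-(benzyloxy)-2-oxo-2H-pyran-6-yl]acetic acid | OC(=O)Cc1cc(OCc2ccccc2)cc(=O)o1 | intermediate
12 | Meldrum's acid (2,2-dimethyl-1,3-dioxane-4,6-dione) | CC1(C)OC(=O)CC(=O)O1 | starting material
13 | 5-{[4-(benzyloxy)-2-oxo-2H-pyran-6-yl]acetyl}-2,2-dimethyl-1,3-dioxane-4,6-dione (not isolated) | CC1(C)OC(=O)C(C(=O)Cc2cc(OCc3ccccc3)cc(=O)o2)C(=O)O1 | intermediate
14 | allyl 4-[4-(benzyloxy)-2-oxo-2H-pyran-6-yl]-3-oxobutanoate | C=CCOC(=O)CC(=O)Cc1cc(OCc2ccccc2)cc(=O)o1 | intermediate
15 | allyl 2-(2-{[4-(benzyloxy)-2-oxo-2H-pyran-6-yl]methyl}-1,3-dioxolan-2-yl)acetate | C=CCOC(=O)CC1(Cc2cc(OCc3ccccc3)cc(=O)o2)OCCO1 | intermediate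
16 | 2-(2-{[4-(benzyloxy)-2-oxo-2H-pyran-6-yl]methyl}-1,3-dioxolan-2-yl)acetic acid | OC(=O)CC1(Cc2cc(OCc3ccccc3)cc(=O)o2)OCCO1 | intermediate
17 | 5-(benzyloxy)-3-(3-methylbut-1-yn-1-yl)benzyne (not isolated) | CC(C)C#CC1=CC(OCc2ccccc2)=CC#C1 | intermediate
18 | cesium 2-(acyloxy)aryl anion from 16 and 17 (not isolated) | [Cs+].O=C(CC1(Cc2cc(OCc3ccccc3)cc(=O)o2)OCCO1)Oc1cc(OCc2ccccc2)cc(C#CC(C)C)[c-]1 | intermediate
19 | 1-[4-(benzyloxy)-2-hydroxy-6-(3-methylbut-1-yn-1-yl)phenyl]-2-(2-{[4-(benzyloxy)-2-oxo-2H-pyran-6-yl]methyl}-1,3-dioxolan-2-yl)ethan-1-one | CC(C)C#Cc1cc(OCc2ccccc2)cc(O)c1C(=O)CC1(Cc2cc(OCc3ccccc3)cc(=O)o2)OCCO1 | intermediate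
20 | 1-[4-(benzyloxy)-2-hydroxy-6-(3-methylbut-1-yn-1-yl)phenyl]-4-[4-(benzyloxy)-2-oxo-2H-pyran-6-yl]butane-1,3-dione (not isolated) | CC(C)C#Cc1cc(OCc2ccccc2)cc(O)c1C(=O)CC(=O)Cc1cc(OCc2ccccc2)cc(=O)o1 | intermediate
21 | racemic 7-(benzyloxy)-2-{[4-(benzyloxy)-2-oxo-2H-pyran-6-yl]methyl}-2-hydroxy-5-(3-methylbut-1-yn-1-yl)-2,3-dihydro-4H-chromen-4-one | CC(C)C#Cc1cc(OCc2ccccc2)cc2c1C(=O)CC(O)(Cc1cc(OCc3ccccc3)cc(=O)o1)O2 | intermediate
22 | (S)-1-phenylethanol | C[C@H](O)c1ccccc1 | starting material
23 | (2R)-7-(benzyloxy)-2-{[4-(benzyloxy)-2-oxo-2H-pyran-6-yl]methyl}-5-(3-methylbut-1-yn-1-yl)-2-[(1S)-1-phenylethoxy]-2,3-dihydro-4H-chromen-4-one | CC(C)C#Cc1cc(OCc2ccccc2)cc2c1C(=O)C[C@@](O[C@@H](C)c1ccccc1)(Cc1cc(OCc3ccccc3)cc(=O)o1)O2 | intermediate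
24 | (2R)-2,7-dihydroxy-2-[(4-hydroxy-2-oxo-2H-pyran-6-yl)methyl]-5-(3-methylbutyl)-2,3-dihydro-4H-chromen-4-one | CC(C)CCc1cc(O)cc2c1C(=O)C[C@@](O)(Cc1cc(O)cc(=O)o1)O2 | target

**Step count and risks**

Total step count: 12. Longest linear sequence: 9 steps (steps 4 to 12); the aryne precursor is made in 3 steps (steps 1 to 3).

Steps most likely to fail:

Step 9. The carboxylate may add to the wrong aryne carbon, the aryl anion may be protonated before the acyl shift (leaving an aryl ester), or the aryne may be consumed by cycloaddition with the pyranone. The fallback does the insertion on the simplest acid with a halogen as director and attaches the pyranone afterwards. It sets out from 5: its fluoride-generated 3-bromoaryne and acetic acid (CsF, THF, 125 °C) should give 1-[4-(benzyloxy)-2-bromo-6-hydroxyphenyl]ethan-1-one F1 with halogen-directed regiocontrol. Sonogashira coupling of F1 with 6 (PdCl2(PPh3)2, CuI, Et3N, 60 °C) gives 1-[4-(benzyloxy)-2-hydroxy-6-(3-methylbut-1-yn-1-yl)phenyl]ethan-1-one F2. Acid 11 is converted with CDI into 1-{[4-(benzyloxy)-2-oxo-2H-pyran-6-yl]acetyl}imidazole F3, which C-acylates the dilithium phenoxide-enolate of F2 (LiN(SiMe3)2, 3 equiv, THF, −78 °C; Claisen condensation of the Baker–Venkataraman type). Mild acidic work-up returns to the route at hemiketal 21, so that steps 6 to 8 and 10 are not needed.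

Step 11. The oxocarbenium ion at C2 may lose a C3 proton, draining material to the chromone, or the hindered secondary alcohol may exchange too slowly and give diastereomers that do not separate. The fallback sets out from 21 and uses an unhindered achiral alcohol with chromatographic resolution in place of the auxiliary. Benzyl alcohol as co-solvent (PPTS, CH2Cl2, 0 °C) should give racemic 2,7-bis(benzyloxy)-2-{[4-(benzyloxy)-2-oxo-2H-pyran-6-yl]methyl}-5-(3-methylbut-1-yn-1-yl)-2,3-dihydro-4H-chromen-4-one F4. Its enantiomers are separated by preparative chromatography on a chiral stationary phase to give the (2R)-enantiomer F5. Hydrogenation of F5 under the conditions of step 12 comes back to the route at 24.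

Step 12. During the long exposure needed for four reductive events, the pyranone hydroxyl that is unveiled may catalyse epimerization at C2, the hindered ketal ether may cleave incompletely, or the pyranone may be over-reduced. The fallback sets out from 21 and changes the order of events. Hydrogenation (H2, Pd/C, EtOAc) first gives the racemic, fully deprotected 2,7-dihydroxy-2-[(4-hydroxy-2-oxo-2H-pyran-6-yl)methyl]-5-(3-methylbutyl)-2,3-dihydro-4H-chromen-4-one F6. Ketal exchange of F6 with 22 (PPTS, 4 Å MS) and chromatographic separation at C2 gives (2R)-7-hydroxy-2-[(4-hydroxy-2-oxo-2H-pyran-6-yl)methyl]-5-(3-methylbutyl)-2-[(1S)-1-phenylethoxy]-2,3-dihydro-4H-chromen-4-one F7. A brief hydrogenolysis that has to cleave only the single 1-phenylethyl ether then comes back to the route at 24.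

**Further compounds**

F1 | step 9 | 1-[4-(benzyloxy)-2-bromo-6-hydroxyphenyl]ethan-1-one | CC(=O)c1c(O)cc(OCc2ccccc2)cc1Br
F2 | step 9 | 1-[4-(benzyloxy)-2-hydroxy-6-(3-methylbut-1-yn-1-yl)phenyl]ethan-1-one | CC(=O)c1c(O)cc(OCc2ccccc2)cc1C#CC(C)C
F3 | step 9 | 1-{[4-(benzyloxy)-2-oxo-2H-pyran-6-yl]acetyl}imidazole | O=C(Cc1cc(OCc2ccccc2)cc(=O)o1)n1ccnc1
F4 | step 11 | racemic 2,7-bis(benzyloxy)-2-{[4-(benzyloxy)-2-oxo-2H-pyran-6-yl]methyl}-5-(3-methylbut-1-yn-1-yl)-2,3-dihydro-4H-chromen-4-one | CC(C)C#Cc1cc(OCc2ccccc2)cc2c1C(=O)CC(OCc1ccccc1)(Cc1cc(OCc3ccccc3)cc(=O)o1)O2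
F5 | step 11 | (2R)-2,7-bis(benzyloxy)-2-{[4-(benzyloxy)-2-oxo-2H-pyran-6-yl]methyl}-5-(3-methylbut-1-yn-1-yl)-2,3-dihydro-4H-chromen-4-one | CC(C)C#Cc1cc(OCc2ccccc2)cc2c1C(=O)C[C@@](OCc1ccccc1)(Cc1cc(OCc3ccccc3)cc(=O)o1)O2
F6 | step 12 | racemic 2,7-dihydroxy-2-[(4-hydroxy-2-oxo-2H-pyran-6-yl)methyl]-5-(3-methylbutyl)-2,3-dihydro-4H-chromen-4-one | CC(C)CCc1cc(O)cc2c1C(=O)CC(O)(Cc1cc(O)cc(=O)o1)O2
F7 | step 12 | (2R)-7-hydroxy-2-[(4-hydroxy-2-oxo-2H-pyran-6-yl)methyl]-5-(3-methylbutyl)-2-[(1S)-1-phenylethoxy]-2,3-dihydro-4H-chromen-4-one | CC(C)CCc1cc(O)cc2c1C(=O)C[C@@](O[C@@H](C)c1ccccc1)(Cc1cc(O)cc(=O)o1)O2
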